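The earlier runs and the new flask come from a simulation for substances that don't exist, noise included.

The ratio of partner to starting material is the first thing to read. Taken as a ceiling of one partner for each product, it allows 0.700 of the charge in theta and 0.170 in eta. Partner is the limiting reagent in both, since even after the protic impurity takes its share of starting material, partner is the smaller amount.

| flask | starting material | partner | protic impurity | free catalyst | remark | time |
|---|---|---|---|---|---|---|
| larch | 0.80 M | 0.20 equiv | 0.080 M | 15 mol% | run made earlier |  |
| alder | 0.80 M | 0.82 equiv | 0.080 M | 15 mol% | run made earlier |  |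
| oak | 1.2 M | 0.70 equiv | 0.080 M | 15 mol% | run made earlier |  |
| theta | 0.80 M | 0.700 equiv | 0.0800 M | 15 mol% |  | 10 h |
| eta | 1.2 M | 0.170 equiv | 0.0800 M | 15 mol% |  | 10 h |

| run | time / h | product / % | starting material / % |
|---|---|---|---|
| larch | 0.417 | 2.8 | 85.6 |
| larch | 0.667 | 1.4 | 86.5 |
| larch | 1.00 | 3.1 | 84.2 |
| larch | 2.00 | 8.2 | 78.0 |
| larch | 3.00 | 9.9 | 75.6 |
| larch | 5.00 | 14.7 | 71.0 |
| alder | 0.833 | 5.2 | 83.4 |
| alder | 1.50 | 10.0 | 78.5 |
| alder | 2.50 | 14.4 | 73.3 |
| alder | 3.00 | 18.0 | 72.1 |
| alder | 4.00 | 24.7 | 64.4 |
| alder | 5.00 | 27.3 | 59.1 |
| oak | 0.417 | 2.3 | 88.7 |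
| oak | 0.833 | 5.8 | 82.1 |
| oak | 1.33 | 12.8 | 79.4 |
| oak | 2.50 | 21.9 | 69.4 |
| oak | 5.00 | 40.0 | 52.5 |

(readings scatter by 1 percentage point)

* the winner by amount of product, in percent of the starting material charged; "neither" if no more than 2 percentage points parts them (theta / eta / neither)
* how much product is there at the end, in percent of the starting material charged: theta
* how much product is there at the end, in percent of the starting material charged: eta

- where the amount of starting material changes, what is given in equivalents or mol% on it follows

You can solve two versions of the flask in your head. In the first, the catalyst is infinitely quick and product stands at the ceiling. In the second, partner never thins and product climbs a straight line. Alder, at the concentration of theta, sets that line at 0.0546 h⁻¹ of the charge, and oak, at the concentration of eta, sets it at 0.0800 h⁻¹. The real flask lies below the lesser of the two. Divide ceiling by rate: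

theta: 12.8 h

eta: 2.12 h

This is the crossing time, the hour at which the line meets the ceiling and control passes from the catalyst to the supply of partner. Eta crosses well before 10 h, so I expect it just under its ceiling. Theta crosses after it, so in this reckoning it ends short of its ceiling; I bend its line by the falling starting material and assume that partner goes to product. If the rate follows the starting material left after the impurity, 90.0 % of the charge, then doubling alder's time squares the unconverted share:

theta: 46.3 %

So my reckoning has theta winning.

The forecast also named theta, with 43 % for theta and 16.6 % for eta, calling eta “partner-limited, so it nearly reaches its 17% ceiling”.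

The flask gives 40.8 % for theta and 14.6 % for eta, so theta wins.

    2 catalyst intermediate A → spent catalyst (k = 0.0157 M⁻¹ min⁻¹)
    starting material + protic impurity → quenched substrate (k = 0.498 M⁻¹ min⁻¹)
    partner + catalyst intermediate A ⇌ catalyst intermediate B (K = 1.39 M⁻¹, k = 4.82 M⁻¹ min⁻¹)
    catalyst intermediate C → free catalyst + product (k = 2.57 min⁻¹)
    catalyst intermediate B → catalyst intermediate C (k = 0.249 min⁻¹)
    starting material + free catalyst ⇌ catalyst intermediate A (K = 1.40 M⁻¹, k = 0.0135 M⁻¹ min⁻¹)
    partner → decomposed reagent (k = 0.00180 min⁻¹)

Set the crossing time against the half-life of partner by its own decomposition, 6.42 h. Eta crosses sooner, at 2.12 h, and ends with 0.0290 M of decomposed reagent, whereas theta's 12.8 h is twice that half-life, and at 10.0 h theta holds 0.216 M of decomposed reagent, 3.10 % of its partner and 40.8 % of product, under my 46.3 %. The neighbour of eta charged with 0.100 equiv of partner crosses earlier still, at 1.25 h, and gives 8.78 %.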